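**Remark on the chemistry:** the carbinol oxygen of the ring-B partner enters the annulation as its trimethylsilyl ether (22), because a free O–H would be the most likely proton source for the C4a anion. The bonds formed and the carbon skeletons of both partners are unchanged. Compounds 1, 4, 12 and 15 and all reagents on the Conditions lines are assumed to be commercial.

## Structural features

The target is a flavanone. Benzo ring A is fused through C4a–C8a to the dihydropyranone ring C (O1, C2, C3, C4=O), and the catechol ring B is attached at C2. Ring A carries hydroxyls at C5 and C7 that flank a prenyl group at C6, with hydrogen only at C8. Ring B carries hydroxyls at C3' and C4' and an (E)-geranyl chain at C5'. C2 is the only stereocentre, (S)-configured, benzylic and bonded to O1; it has no stereogenic neighbour, so only absolute control is needed. C2 is base-labile, since deprotonation at C3 opens ring C to the chalcone. The three trisubstituted alkenes are sensitive to acid, electrophiles, hydrogenation and metathesis catalysts, and a prenyl group beside a free phenol can cyclise to a chroman in strong acid. The real difficulty is to place the prenyl group at C6 and not C8, and to close ring C without eroding C2. The key step uses the contiguous triad C8a(–O1), C4a(–C4 acyl), C5(–O): an oxygen nucleophile and an acyl electrophile delivered across C4a–C8a of a 3-alkoxyaryne match this pattern in position and polarity, and a ring-A precursor with the prenyl group between two equivalent oxygens removes the C6/C8 question.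

## Logic of the disconnections

**26 to 25.** The four aryl O–CH2 acetal bonds are cut. All four phenols must be masked against organolithium reagents, the aryne and base, and the acetal oxygens also serve as metalation directors and as the aryne-distorting group at C5. The forward step must use acid mild enough to leave the alkenes and the 6-prenyl/phenol pair alone.

**25 to 11 and 22 (through 23 and 24).** O1–C8a and C4–C4a are cut, which opens ring C. This splits the molecule into two fragments of similar size, puts the stereocentre into an acyclic carbinol that is easy to make, and leaves a ring-A piece whose substitution is symmetric about the prenyl group. The forward step must add the oxygen at the aryne carbon remote from the C5 oxygen, acylate the C4a anion before it is protonated, and leave C2 untouched. For that reason 22 carries no O–H.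

**22 to 21 to 20.** The O–Si bond and then the carbinol C–H bond are cut. Asymmetric ketone reduction is the most dependable way to the benzylic (S)-centre. The forward step must reduce the ketone enantioselectively without touching the three alkenes.

**20 to 19 to 18.** The oxidation level is adjusted and the bond between the carbinol carbon and the ester α-carbon is cut (acetate aldol). This reduces the chain to an aldehyde. The aldol needs no stereocontrol because the centre is erased by oxidation.

**18 to 14 and 15 (through 16 and 17), then 13 and 12.** The aryl–CH2 bond of the geranyl chain is cut, then the acetal C–O bonds, then the two O–CH2 bonds. The bromine of 12 marks the correct ring carbon. The forward step must be a clean SN2 allylation that keeps the E geometry, and the aldehyde must be masked during halogen–lithium exchange.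

**11 to 8 (through 9 and 10).** The aryl C–Si and O–S bonds are cut. The ortho-silyl triflate is traced to an ortho-bromophenol by the retro-Brook logic. The forward step must avoid strong acid near the acetal ethers and the prenyl group.

**8 to 7.** The C–Br bond is cut. The two free ring positions of 7 are equivalent and the para position is blocked, so only chemoselectivity against the alkene is needed.

**7 to 6, then 3 and 4 (through 5), then 2 and 1.** The O–Si bond, the aryl–CH2 bond of the prenyl group, the O–Si bond again and two O–CH2 bonds are cut. Lithiation between the two acetal oxygens puts the prenyl group on the symmetry axis. The forward steps need a bulky silyl group to confine metalation to that carbon, and a controlled partial alkylation of the symmetric triol 1.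

## Other disconnections considered

**Alternative 1:** Enol ether ring-closing metathesis.
- **Cut:** the C3=C4 bond of the 4-triethylsilyloxy-2H-chromene A1, leading back to the diene A2 (vinyl group on C2, silyl enol ether on C4a).
- **Forward step:** a ruthenium alkylidene such as the second-generation Grubbs catalyst would close ring C of A2 to A1. Mild hydrolysis of the enol ether would then give 25.
- **In favour:** ring closure is neutral, C2 is set before cyclisation and is never exposed to base at the ketone stage, and enol ether metathesis to 4-silyloxychromenes is a known reaction class.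
- **Against, here:** the prenyl group and the two geranyl alkenes can also engage the ruthenium carbene (truncation by cross metathesis, or macrocyclisation). Forming an electron-rich trisubstituted enol ether alkene needs forcing conditions, under which allyl aryl ethers can isomerise. A2 needs a ring-A acetophenone with O8a free, O5 and O7 protected and prenyl at C6, and symmetry does not help there.
- **Comparison:** on structure both plans keep C2 as a spectator. Alternative 1 is the better of the two on base exposure of the product and on the precedent for its ring closure. It is weaker on chemoselectivity among four alkenes. On step economy it is likely longer, because ring A must be acylated and differentiated and the silyl enol ether adds a step.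

**Alternative 2:** Danheiser benzannulation.
- **Cut:** the whole of ring A (C8–C8a, C5–C6, C7–C8, C4a–C5), leading back to the (S)-6-diazoacetyl dihydropyranone A4 and the prenyl siloxyalkyne A5.
- **Forward step:** irradiation of A4 would trigger Wolff rearrangement to a vinylketene, regioselective [2+2] addition of A5, 4π ring opening and 6π closure, and tautomerisation to the phenol A3.
- **In favour:** the ring-A pattern (free 5-OH, 6-prenyl, 7-silyloxy, 8-H) follows from the connectivity of the two components alone. The medium is neutral and the 5-OH emerges free and hydrogen-bonded.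
- **Against, here:** A4 is a vinylogous ester with a diazoacetyl group on its enol ether carbon, which means a long synthesis with hazardous diazo chemistry. The enone chromophore of A4 can undergo photocycloaddition with the geranyl alkenes. The ketene and carbene intermediates can add to the alkenes. A5 is moisture-sensitive and needs several steps.
- **Comparison:** on regiochemical certainty for ring A this plan is the equal or the better of the aryne plan, which relies on distortion-controlled addition. On C2 the two are equal, since it is a spectator in both. On mechanism it strings four pericyclic events together, each of which must outrun side reactions of three alkenes. On step economy and safety it is clearly worse, because ring A is built from acyclic pieces and ring C must already be present in enantiopure form.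

**Alternative 3:** Enantioselective carbenoid C–H insertion.
- **Cut:** the C2–C3 bond, leading back to the aryl diazomethyl ketone A7, whose O1 carries the ring-B benzyl group.
- **Forward step:** a chiral dirhodium tetracarboxylate Rh2(O2CR*)4 (rhodium divalent) would convert A7 into a carbenoid that inserts into the benzylic O–CH2 C–H bond, closing ring C and setting C2 in A6.
- **In favour:** ring and stereocentre are made in one catalytic step from an achiral ether. The ring-B fragment shrinks to a benzylic electrophile, which is shorter than the seven-step ring-B sequence of the chosen plan. Chromanone formation by this insertion has closer precedent than the aryne annulation.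
- **Against, here:** enantiocontrol with acceptor-only carbenoids is usually modest, and the only stereocentre would rest entirely on it. O1 can attack the carbenoid to give an oxonium ylide and a [1,2]-benzyl shift to a benzofuranone. Cyclopropanation of three alkenes and Buchner-type addition to ring B compete. A7 has the same ring-A regiochemical problem plus a diazoketone synthesis.
- **Comparison:** on precedent for the ring closure and on ring-B step count alternative 3 is the better. On stereochemical reliability the chosen plan is better, because it separates a dependable ketone reduction from the ring closure. Overall step economy is roughly equal once the ring-A acid for A7 is counted.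

Key step: step 14

## Route

**Step 1**
Reactants: 1 phloroglucinol
Product: 2 3,5-bis(methoxymethoxy)phenol
Conditions: MOMCl (2.0 equiv), i-Pr2NEt, DMF, 0 °C → rt; chromatography
Reagents that add atoms: chloromethyl methyl ether, COCCl
Why: Williamson-type O-alkylation; the threefold symmetry of 1 allows only one bis-ether, so the only issue is the degree of alkylation, which stoichiometry and chromatography handle, and the mono-ether can be resubjected.

**Step 2**
Reactants: 2 3,5-bis(methoxymethoxy)phenol
Product: 3 [3,5-bis(methoxymethoxy)phenoxy]tri(propan-2-yl)silane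
Conditions: TIPSCl, imidazole, DMF, rt
Reagents that add atoms: chlorotri(propan-2-yl)silane, CC(C)[Si](Cl)(C(C)C)C(C)C
Why: Silyl ether formation; the bulky silyl group removes the acidic phenol proton before step 3 and shields C2 and C6, so that metalation should be confined to C4.

**Step 3**
Reactants: 3 [3,5-bis(methoxymethoxy)phenoxy]tri(propan-2-yl)silane; 4 prenyl bromide
Product: 6 [3,5-bis(methoxymethoxy)-4-(3-methylbut-2-en-1-yl)phenoxy]tri(propan-2-yl)silane, via aryllithium 5 (not isolated)
Conditions: n-BuLi, THF, 0 °C; CuBr·SMe2 (0.2 equiv), 4, −78 °C → rt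
Reagents that add atoms: none
Why: Directed ortho-metalation, in which the two acetal oxygens jointly direct n-BuLi to the carbon between them; copper-mediated SN2 allylation of 5 with the primary allylic bromide should install the prenyl group without allylic transposition.

**Step 4**
Reactants: 6 [3,5-bis(methoxymethoxy)-4-(3-methylbut-2-en-1-yl)phenoxy]tri(propan-2-yl)silane
Product: 7 3,5-bis(methoxymethoxy)-4-(3-methylbut-2-en-1-yl)phenol
Conditions: TBAF, AcOH, THF, 0 °C
Reagents that add atoms: none
Why: Fluoride-induced desilylation driven by Si–F bond formation; the acetic acid buffer protects the electron-rich phenoxide, and the acetal ethers and the alkene are inert.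

**Step 5**
Reactants: 7 3,5-bis(methoxymethoxy)-4-(3-methylbut-2-en-1-yl)phenol
Product: 8 2-bromo-3,5-bis(methoxymethoxy)-4-(3-methylbut-2-en-1-yl)phenol
Conditions: NBS (1.0 equiv), CH2Cl2, −78 °C
Reagents that add atoms: N-bromosuccinimide, O=C1CCC(=O)N1Br
Why: Electrophilic aromatic bromination; C2 and C6 are equivalent, activated by the ortho hydroxyl and a para acetal oxygen, and the para position is blocked, so one equivalent of NBS at low temperature should brominate the ring well before the prenyl alkene.

**Step 6**
Reactants: 8 2-bromo-3,5-bis(methoxymethoxy)-4-(3-methylbut-2-en-1-yl)phenol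
Product: 11 3,5-bis(methoxymethoxy)-4-(3-methylbut-2-en-1-yl)-2-(trimethylsilyl)phenyl trifluoromethanesulfonate, via O-trimethylsilyl ether 9 (not isolated), via lithium ortho-silylphenoxide 10 (not isolated)
Conditions: HMDS, THF, 65 °C, then evaporation; n-BuLi, THF, −78 °C; PhNTf2, −78 °C → rt; aq. NH4Cl
Reagents that add atoms: hexamethyldisilazane, C[Si](C)(C)N[Si](C)(C)C; N-phenylbis(trifluoromethanesulfonimide), O=S(=O)(N(c1ccccc1)S(=O)(=O)C(F)(F)F)C(F)(F)F
Why: O-silylation, bromine–lithium exchange and anionic 1,3 O-to-C silyl shift (retro-Brook rearrangement) should give 10, which is triflated in the same flask; this is the standard sequence to ortho-silylaryl triflates, with PhNTf2 chosen over Tf2O to keep triflic acid away from the acetal ethers and the alkene.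

**Step 7**
Reactants: 12 3-bromo-4,5-dihydroxybenzaldehyde
Product: 13 3-bromo-4,5-bis(methoxymethoxy)benzaldehyde
Conditions: MOMCl, i-Pr2NEt, CH2Cl2, 0 °C → rt
Reagents that add atoms: chloromethyl methyl ether, COCCl
Why: O-alkylation of both catechol hydroxyls; the aldehyde lowers the phenol pKa, so an amine base suffices.

**Step 8**
Reactants: 13 3-bromo-4,5-bis(methoxymethoxy)benzaldehyde
Product: 14 1-bromo-5-(dimethoxymethyl)-2,3-bis(methoxymethoxy)benzene
Conditions: HC(OMe)3, PPTS (cat.), MeOH, rt; Et3N
Reagents that add atoms: trimethyl orthoformate, COC(OC)OC; methanol, CO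
Why: Acid-catalysed acetalisation driven by the orthoformate as water scavenger masks the aldehyde against n-BuLi; the weak acid at room temperature should leave the aryl acetal ethers intact.

**Step 9**
Reactants: 14 1-bromo-5-(dimethoxymethyl)-2,3-bis(methoxymethoxy)benzene; 15 geranyl bromide
Product: 18 3-[(2E)-3,7-dimethylocta-2,6-dien-1-yl]-4,5-bis(methoxymethoxy)benzaldehyde, via aryllithium 16 (not isolated), via geranylated dimethyl acetal 17 (not isolated)
Conditions: n-BuLi, THF, −78 °C; CuBr·SMe2 (0.2 equiv), 15, −78 → 0 °C; then 10% aq. oxalic acid, THF, rt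
Reagents that add atoms: water, O
Why: Bromine–lithium exchange outruns any deprotonation and the ortho acetal oxygen stabilises 16; copper-catalysed SN2 coupling with the primary allylic bromide should keep the E geometry; benzaldehyde dimethyl acetals hydrolyse in dilute acid far faster than aryl MOM ethers, so the work-up should release only the aldehyde.

**Step 10**
Reactants: 18 3-[(2E)-3,7-dimethylocta-2,6-dien-1-yl]-4,5-bis(methoxymethoxy)benzaldehyde
Product: 19 methyl (3RS)-3-{3-[(2E)-3,7-dimethylocta-2,6-dien-1-yl]-4,5-bis(methoxymethoxy)phenyl}-3-hydroxypropanoate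
Conditions: LiN(i-Pr)2, MeOAc, THF, −78 °C; then 18; aq. NH4Cl
Reagents that add atoms: methyl acetate, CC(=O)OC
Why: Aldol addition of the lithium enolate of methyl acetate to a non-enolisable aldehyde; the new centre is formed racemic on purpose, since step 11 erases it.

**Step 11**
Reactants: 19 methyl (3RS)-3-{3-[(2E)-3,7-dimethylocta-2,6-dien-1-yl]-4,5-bis(methoxymethoxy)phenyl}-3-hydroxypropanoate
Product: 20 methyl 3-{3-[(2E)-3,7-dimethylocta-2,6-dien-1-yl]-4,5-bis(methoxymethoxy)phenyl}-3-oxopropanoate
Conditions: Dess–Martin periodinane, NaHCO3, CH2Cl2, 0 °C → rt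
Reagents that add atoms: none
Why: Dess–Martin oxidation of a benzylic secondary alcohol under buffered, near-neutral conditions; alkenes and acetal ethers should be untouched.

**Step 12**
Reactants: 20 methyl 3-{3-[(2E)-3,7-dimethylocta-2,6-dien-1-yl]-4,5-bis(methoxymethoxy)phenyl}-3-oxopropanoate
Product: 21 methyl (3S)-3-{3-[(2E)-3,7-dimethylocta-2,6-dien-1-yl]-4,5-bis(methoxymethoxy)phenyl}-3-hydroxypropanoate
Conditions: RuCl[(S,S)-TsDPEN](p-cymene) (1 mol%), HCO2H–Et3N (5:2), DMF, 30 °C
Reagents that add atoms: none
Why: Noyori asymmetric transfer hydrogenation; the (S,S)-configured ruthenium amido hydride delivers hydride in a six-membered outer-sphere transition state with the aryl group held beside the η6-arene by a CH/π contact, which gives (S)-carbinols from aryl ketones, and isolated alkenes are not reduced.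

**Step 13**
Reactants: 21 methyl (3S)-3-{3-[(2E)-3,7-dimethylocta-2,6-dien-1-yl]-4,5-bis(methoxymethoxy)phenyl}-3-hydroxypropanoate
Product: 22 methyl (3S)-3-{3-[(2E)-3,7-dimethylocta-2,6-dien-1-yl]-4,5-bis(methoxymethoxy)phenyl}-3-(trimethylsilyloxy)propanoate
Conditions: TMSCl, Et3N, CH2Cl2, 0 °C
Reagents that add atoms: chlorotrimethylsilane, C[Si](C)(C)Cl
Why: Silyl ether formation; it removes the only O–H proton of the annulation partner, and the same fluoride that triggers the aryne cleaves it again.

**Step 14**
Reactants: 11 3,5-bis(methoxymethoxy)-4-(3-methylbut-2-en-1-yl)-2-(trimethylsilyl)phenyl trifluoromethanesulfonate; 22 methyl (3S)-3-{3-[(2E)-3,7-dimethylocta-2,6-dien-1-yl]-4,5-bis(methoxymethoxy)phenyl}-3-(trimethylsilyloxy)propanoate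
Product: 25 (2S)-2-{3-[(2E)-3,7-dimethylocta-2,6-dien-1-yl]-4,5-bis(methoxymethoxy)phenyl}-5,7-bis(methoxymethoxy)-6-(3-methylbut-2-en-1-yl)-2,3-dihydro-4H-chromen-4-one, via aryne 23 (not isolated), via caesium alkoxide 24 (not isolated)
Conditions: CsF (3 equiv), 18-crown-6, THF, 0 °C → rt; 11 (1.3 equiv); pH 7 phosphate buffer
Reagents that add atoms: none
Why: Proposed new method: fluoride attacks the aryl C–Si bond of 11 and the aryl anion expels triflate to give 23, while fluoride (and later the released methoxide) cleaves the O–Si bond of 22 to give 24 in a flask that holds no O–H proton. The C5 acetal oxygen beside C4a distorts the aryne inductively, so 24 should add at the remote carbon C8a (O1–C8a) and leave the negative charge at C4a, ortho to that oxygen. The C4a anion then attacks the ester carbonyl in a 6-exo-trig acyl substitution (C4a–C4); collapse of the tetrahedral intermediate closes ring C and releases methoxide, which the silyl groups take up as methoxytrimethylsilane. The closest known reaction types are the fluoride-induced annulation of arynes with salicylate esters to xanthones, the insertion of arynes into the C–O bond of carboxylic acids leading to chroman-4-ones, and the Parham-type cycloacylation of ortho-metalated aryl ethers. No stereocentre is created: the carbinol C–O bond is never broken, so the (S) centre from step 12 becomes (2S) with retention. Two selectivities are needed: addition at C8a and not C4a, which the 3-alkoxy pattern of 23 secures, and acylation of the C4a anion before protonation, which the silyl masking of the hydroxyl, the aprotic solvent and the intramolecular six-membered trajectory secure. The medium stays weakly basic, which should spare the alkenes and the acetal ethers, and a short reaction time with a buffered quench should spare the base-sensitive C2 centre of 25.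

**Step 15**
Reactants: 25 (2S)-2-{3-[(2E)-3,7-dimethylocta-2,6-dien-1-yl]-4,5-bis(methoxymethoxy)phenyl}-5,7-bis(methoxymethoxy)-6-(3-methylbut-2-en-1-yl)-2,3-dihydro-4H-chromen-4-one
Product: 26 target
Conditions: 3 M aq. HCl, MeOH, 40 °C
Reagents that add atoms: none
Why: Acid-catalysed acetal solvolysis should remove all four MOM groups as dimethoxymethane; C2 is stable in acid, because its racemisation needs base-induced ring opening.

## Compound list

1 | phloroglucinol (benzene-1,3,5-triol) | Oc1cc(O)cc(O)c1 | starting material
2 | 3,5-bis(methoxymethoxy)phenol | COCOc1cc(O)cc(OCOC)c1 | intermediate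
3 | [3,5-bis(methoxymethoxy)phenoxy]tri(propan-2-yl)silane | COCOc1cc(O[Si](C(C)C)(C(C)C)C(C)C)cc(OCOC)c1 | intermediate
4 | prenyl bromide (1-bromo-3-methylbut-2-ene) | CC(C)=CCBr | starting material
5 | [2,6-bis(methoxymethoxy)-4-(triisopropylsilyloxy)phenyl]lithium | COCOc1cc(O[Si](C(C)C)(C(C)C)C(C)C)cc(OCOC)c1[Li] | intermediate
6 | [3,5-bis(methoxymethoxy)-4-(3-methylbut-2-en-1-yl)phenoxy]tri(propan-2-yl)silane | COCOc1cc(O[Si](C(C)C)(C(C)C)C(C)C)cc(OCOC)c1CC=C(C)C | intermediate
7 | 3,5-bis(methoxymethoxy)-4-(3-methylbut-2-en-1-yl)phenol | COCOc1cc(O)cc(OCOC)c1CC=C(C)C | intermediate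
8 | 2-bromo-3,5-bis(methoxymethoxy)-4-(3-methylbut-2-en-1-yl)phenol | COCOc1cc(O)c(Br)c(OCOC)c1CC=C(C)C | intermediate
9 | [2-bromo-3,5-bis(methoxymethoxy)-4-(3-methylbut-2-en-1-yl)phenoxy]trimethylsilane | COCOc1cc(O[Si](C)(C)C)c(Br)c(OCOC)c1CC=C(C)C | intermediate
10 | lithium 3,5-bis(methoxymethoxy)-4-(3-methylbut-2-en-1-yl)-2-(trimethylsilyl)phenolate | [Li+].COCOc1cc([O-])c([Si](C)(C)C)c(OCOC)c1CC=C(C)C | intermediate
11 | 3,5-bis(methoxymethoxy)-4-(3-methylbut-2-en-1-yl)-2-(trimethylsilyl)phenyl trifluoromethanesulfonate | COCOc1cc(OS(=O)(=O)C(F)(F)F)c([Si](C)(C)C)c(OCOC)c1CC=C(C)C | intermediate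
12 | 3-bromo-4,5-dihydroxybenzaldehyde | O=Cc1cc(O)c(O)c(Br)c1 | starting material
13 | 3-bromo-4,5-bis(methoxymethoxy)benzaldehyde | O=Cc1cc(Br)c(OCOC)c(OCOC)c1 | intermediate
14 | 1-bromo-5-(dimethoxymethyl)-2,3-bis(methoxymethoxy)benzene | COC(OC)c1cc(Br)c(OCOC)c(OCOC)c1 | intermediate
15 | geranyl bromide ((2E)-1-bromo-3,7-dimethylocta-2,6-diene) | CC(C)=CCC/C(C)=C/CBr | starting material
16 | [5-(dimethoxymethyl)-2,3-bis(methoxymethoxy)phenyl]lithium | COC(OC)c1cc([Li])c(OCOC)c(OCOC)c1 | intermediate
17 | 5-(dimethoxymethyl)-1-[(2E)-3,7-dimethylocta-2,6-dien-1-yl]-2,3-bis(methoxymethoxy)benzene | CC(C)=CCC/C(C)=C/Cc1cc(C(OC)OC)cc(OCOC)c1OCOC | intermediate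
18 | 3-[(2E)-3,7-dimethylocta-2,6-dien-1-yl]-4,5-bis(methoxymethoxy)benzaldehyde | CC(C)=CCC/C(C)=C/Cc1cc(C=O)cc(OCOC)c1OCOC | intermediate
19 | methyl (3RS)-3-{3-[(2E)-3,7-dimethylocta-2,6-dien-1-yl]-4,5-bis(methoxymethoxy)phenyl}-3-hydroxypropanoate (racemic) | CC(C)=CCC/C(C)=C/Cc1cc(C(O)CC(=O)OC)cc(OCOC)c1OCOC | intermediate
20 | methyl 3-{3-[(2E)-3,7-dimethylocta-2,6-dien-1-yl]-4,5-bis(methoxymethoxy)phenyl}-3-oxopropanoate | CC(C)=CCC/C(C)=C/Cc1cc(C(=O)CC(=O)OC)cc(OCOC)c1OCOC | intermediate
21 | methyl (3S)-3-{3-[(2E)-3,7-dimethylocta-2,6-dien-1-yl]-4,5-bis(methoxymethoxy)phenyl}-3-hydroxypropanoate | CC(C)=CCC/C(C)=C/Cc1cc([C@@H](O)CC(=O)OC)cc(OCOC)c1OCOC | intermediate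
22 | methyl (3S)-3-{3-[(2E)-3,7-dimethylocta-2,6-dien-1-yl]-4,5-bis(methoxymethoxy)phenyl}-3-(trimethylsilyloxy)propanoate | CC(C)=CCC/C(C)=C/Cc1cc([C@@H](O[Si](C)(C)C)CC(=O)OC)cc(OCOC)c1OCOC | intermediate
23 | 3,5-bis(methoxymethoxy)-4-(3-methylbut-2-en-1-yl)benzyne (1,2-didehydrobenzene) | COCOC1=CC#CC(OCOC)=C1CC=C(C)C | intermediate
24 | caesium (1S)-1-{3-[(2E)-3,7-dimethylocta-2,6-dien-1-yl]-4,5-bis(methoxymethoxy)phenyl}-3-methoxy-3-oxopropan-1-olate | [Cs+].CC(C)=CCC/C(C)=C/Cc1cc([C@@H]([O-])CC(=O)OC)cc(OCOC)c1OCOC | intermediate
25 | (2S)-2-{3-[(2E)-3,7-dimethylocta-2,6-dien-1-yl]-4,5-bis(methoxymethoxy)phenyl}-5,7-bis(methoxymethoxy)-6-(3-methylbut-2-en-1-yl)-2,3-dihydro-4H-chromen-4-one | CC(C)=CCC/C(C)=C/Cc1cc([C@@H]2CC(=O)c3c(cc(OCOC)c(CC=C(C)C)c3OCOC)O2)cc(OCOC)c1OCOC | intermediate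
26 | (2S)-2-{3-[(2E)-3,7-dimethylocta-2,6-dien-1-yl]-4,5-dihydroxyphenyl}-5,7-dihydroxy-6-(3-methylbut-2-en-1-yl)-2,3-dihydro-4H-chromen-4-one | CC(C)=CCC/C(C)=C/Cc1cc([C@@H]2CC(=O)c3c(cc(O)c(CC=C(C)C)c3O)O2)cc(O)c1O | target

## Step count and least certain steps

Total: 15 steps. Longest linear sequence: 9 steps (steps 7 to 13, then 14 and 15). The ring-A branch is 6 steps (steps 1 to 6).

**Step 14 (key step, new reaction type).**
- **What may go wrong:** protonation of the C4a anion before acyl transfer, including internal proton transfer from the ester α-methylene; fragmentation of the free alkoxide by retro-aldol or β-elimination; consumption of the aryne by the released methoxide; and base-mediated opening and re-closure of ring C, which would erode C2.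
- **Fallback (known chemistry), from 20 and 8 back to 25:** reduction of 20 with RuCl[(R,R)-TsDPEN](p-cymene) and HCO2H–Et3N should give methyl (3R)-3-{3-[(2E)-3,7-dimethylocta-2,6-dien-1-yl]-4,5-bis(methoxymethoxy)phenyl}-3-hydroxypropanoate F1. Mitsunobu etherification of F1 with 8 (PPh3, DIAD, toluene, 0 °C) should invert the carbinol and give methyl (3S)-3-[2-bromo-3,5-bis(methoxymethoxy)-4-(3-methylbut-2-en-1-yl)phenoxy]-3-{3-[(2E)-3,7-dimethylocta-2,6-dien-1-yl]-4,5-bis(methoxymethoxy)phenyl}propanoate F2. Aminolysis with the aluminium amide from AlMe3 and MeNHOMe·HCl (CH2Cl2, 0 °C → rt) should give the Weinreb amide (3S)-3-[2-bromo-3,5-bis(methoxymethoxy)-4-(3-methylbut-2-en-1-yl)phenoxy]-3-{3-[(2E)-3,7-dimethylocta-2,6-dien-1-yl]-4,5-bis(methoxymethoxy)phenyl}-N-methoxy-N-methylpropanamide F3. Bromine–lithium exchange with t-BuLi (THF, −78 °C) and Parham cyclisation onto the amide should give 25 on work-up. The weak point of this detour is partial ionisation of the electron-rich benzylic alcohol during the Mitsunobu step.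

**Step 5.**
- **What may go wrong:** electrophilic attack of bromine on the prenyl alkene (bromonium formation, possibly with capture by a neighbouring acetal oxygen) and double bromination of the very electron-rich ring.
- **Fallback, from 7 back to 11 (replaces steps 5 and 6, no halogen):** carbamoylation of 7 with isopropyl isocyanate and Et3N should give 3,5-bis(methoxymethoxy)-4-(3-methylbut-2-en-1-yl)phenyl N-(propan-2-yl)carbamate F4. In situ N-silylation (TBSOTf, TMEDA), carbamate-directed ortho-lithiation (n-BuLi, TMEDA, −78 °C) between the carbamate and the acetal oxygen, and a TMSCl quench should give 3,5-bis(methoxymethoxy)-4-(3-methylbut-2-en-1-yl)-2-(trimethylsilyl)phenyl N-(propan-2-yl)carbamate F5. Carbamate cleavage with DBU and Et2NH in MeCN at 40 °C, followed by PhNTf2 in the same flask, should give 11.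

**Step 9.**
- **What may go wrong:** allylic transposition (attack at the tertiary terminus of the geranyl unit), partial loss of E geometry, coupling of 16 with the butyl bromide formed in the exchange, or acetal hydrolysis running on into loss of a MOM group.
- **Fallback, from 13 back to 18 (replaces steps 8 and 9, tolerates the free aldehyde):** Miyaura borylation of 13 (B2pin2, Pd(dppf)Cl2, KOAc, dioxane, 80 °C) should give 3,4-bis(methoxymethoxy)-5-(4,4,5,5-tetramethyl-1,3,2-dioxaborolan-2-yl)benzaldehyde F6. Suzuki–Miyaura allyl–aryl coupling of F6 with 15 (Pd(PPh3)4, K2CO3, THF, 60 °C) should give 18, with the aryl group delivered to the less hindered terminus of the allyl palladium intermediate.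

**Step 15.**
- **What may go wrong:** acid-induced cyclisation of the C6 prenyl group onto the freed C5 or C7 hydroxyl (chroman formation), or cation–olefin cyclisation of the geranyl chain, before the last acetal ether is cleaved.
- **Fallback, from 25 back to 26 (no free Brønsted acid):** TMSOTf and 2,2'-bipyridyl in CH2Cl2 at 0 °C should convert the four aryl MOM ethers into aryl silyl ethers, giving (2S)-2-{3-[(2E)-3,7-dimethylocta-2,6-dien-1-yl]-4,5-bis(trimethylsilyloxy)phenyl}-6-(3-methylbut-2-en-1-yl)-5,7-bis(trimethylsilyloxy)-2,3-dihydro-4H-chromen-4-one F7. Addition of water should hydrolyse F7 to 26.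

## Further compounds

F1 | step 14 | methyl (3R)-3-{3-[(2E)-3,7-dimethylocta-2,6-dien-1-yl]-4,5-bis(methoxymethoxy)phenyl}-3-hydroxypropanoate | CC(C)=CCC/C(C)=C/Cc1cc([C@H](O)CC(=O)OC)cc(OCOC)c1OCOC
F2 | step 14 | methyl (3S)-3-[2-bromo-3,5-bis(methoxymethoxy)-4-(3-methylbut-2-en-1-yl)phenoxy]-3-{3-[(2E)-3,7-dimethylocta-2,6-dien-1-yl]-4,5-bis(methoxymethoxy)phenyl}propanoate | CC(C)=CCC/C(C)=C/Cc1cc([C@@H](Oc2cc(OCOC)c(CC=C(C)C)c(OCOC)c2Br)CC(=O)OC)cc(OCOC)c1OCOC
F3 | step 14 | (3S)-3-[2-bromo-3,5-bis(methoxymethoxy)-4-(3-methylbut-2-en-1-yl)phenoxy]-3-{3-[(2E)-3,7-dimethylocta-2,6-dien-1-yl]-4,5-bis(methoxymethoxy)phenyl}-N-methoxy-N-methylpropanamide | CC(C)=CCC/C(C)=C/Cc1cc([C@@H](Oc2cc(OCOC)c(CC=C(C)C)c(OCOC)c2Br)CC(=O)N(C)OC)cc(OCOC)c1OCOC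
F4 | step 5 | 3,5-bis(methoxymethoxy)-4-(3-methylbut-2-en-1-yl)phenyl N-(propan-2-yl)carbamate | COCOc1cc(OC(=O)NC(C)C)cc(OCOC)c1CC=C(C)C
F5 | step 5 | 3,5-bis(methoxymethoxy)-4-(3-methylbut-2-en-1-yl)-2-(trimethylsilyl)phenyl N-(propan-2-yl)carbamate | COCOc1cc(OC(=O)NC(C)C)c([Si](C)(C)C)c(OCOC)c1CC=C(C)C
F6 | step 9 | 3,4-bis(methoxymethoxy)-5-(4,4,5,5-tetramethyl-1,3,2-dioxaborolan-2-yl)benzaldehyde | O=Cc1cc(B2OC(C)(C)C(C)(C)O2)c(OCOC)c(OCOC)c1
F7 | step 15 | (2S)-2-{3-[(2E)-3,7-dimethylocta-2,6-dien-1-yl]-4,5-bis(trimethylsilyloxy)phenyl}-6-(3-methylbut-2-en-1-yl)-5,7-bis(trimethylsilyloxy)-2,3-dihydro-4H-chromen-4-one | CC(C)=CCC/C(C)=C/Cc1cc([C@@H]2CC(=O)c3c(cc(O[Si](C)(C)C)c(CC=C(C)C)c3O[Si](C)(C)C)O2)cc(O[Si](C)(C)C)c1O[Si](C)(C)C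
A1 | alternative 1 | (2S)-4-triethylsilyloxy-2H-chromene, the silyl enol ether of the tetrakis-O-MOM derivative of the target | CC(C)=CCC/C(C)=C/Cc1cc([C@@H]2C=C(O[Si](CC)(CC)CC)c3c(cc(OCOC)c(CC=C(C)C)c3OCOC)O2)cc(OCOC)c1OCOC
A2 | alternative 1 | triethyl{[1-(2-{[(1S)-1-{3-[(2E)-3,7-dimethylocta-2,6-dien-1-yl]-4,5-bis(methoxymethoxy)phenyl}prop-2-en-1-yl]oxy}-4,6-bis(methoxymethoxy)-5-(3-methylbut-2-en-1-yl)phenyl)ethenyl]oxy}silane | CC(C)=CCC/C(C)=C/Cc1cc([C@H](C=C)Oc2cc(OCOC)c(CC=C(C)C)c(OCOC)c2C(=C)O[Si](CC)(CC)CC)cc(OCOC)c1OCOC
A3 | alternative 2 | (2S)-7-O-triisopropylsilyl-3',4'-bis-O-MOM derivative of the target | CC(C)=CCC/C(C)=C/Cc1cc([C@@H]2CC(=O)c3c(cc(O[Si](C(C)C)(C(C)C)C(C)C)c(CC=C(C)C)c3O)O2)cc(OCOC)c1OCOC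
A4 | alternative 2 | (2S)-6-(2-diazoacetyl)-2-{3-[(2E)-3,7-dimethylocta-2,6-dien-1-yl]-4,5-bis(methoxymethoxy)phenyl}-2,3-dihydro-4H-pyran-4-one | CC(C)=CCC/C(C)=C/Cc1cc([C@@H]2CC(=O)C=C(C(=O)C=[N+]=[N-])O2)cc(OCOC)c1OCOC
A5 | alternative 2 | [(5-methylhex-4-en-1-yn-1-yl)oxy]tri(propan-2-yl)silane | CC(C)=CCC#CO[Si](C(C)C)(C(C)C)C(C)C
A6 | alternative 3 | (2S)-5,7-bis-O-tert-butyldimethylsilyl-3',4'-bis-O-MOM derivative of the target | CC(C)=CCC/C(C)=C/Cc1cc([C@@H]2CC(=O)c3c(cc(O[Si](C)(C)C(C)(C)C)c(CC=C(C)C)c3O[Si](C)(C)C(C)(C)C)O2)cc(OCOC)c1OCOC
A7 | alternative 3 | 2-diazo-1-[2-({3-[(2E)-3,7-dimethylocta-2,6-dien-1-yl]-4,5-bis(methoxymethoxy)phenyl}methoxy)-4,6-bis(tert-butyldimethylsilyloxy)-5-(3-methylbut-2-en-1-yl)phenyl]ethan-1-one | CC(C)=CCC/C(C)=C/Cc1cc(COc2cc(O[Si](C)(C)C(C)(C)C)c(CC=C(C)C)c(O[Si](C)(C)C(C)(C)C)c2C(=O)C=[N+]=[N-])cc(OCOC)c1OCOC
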